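The readings were computed for substances that don't exist, and the scatter is random.

The amounts of Z and L in the earlier runs were enough for the quick number you wanted. Your hunch held: Z stood higher against L on Thursday than on Monday.

| flask | E | D | temperature | remark | time |
|---|---|---|---|---|---|
| Monday's | 0.24 M | 3.2 mM | 55 °C | run made earlier |  |
| Thursday's | 0.24 M | 7.2 mM | 90 °C | run made earlier |  |
| Tuesday's | 0.12 M | 4.8 mM | 55 °C | run made earlier |  |
| elm | 0.24 M | 4.8 mM | 80 °C |  | 4.0 d |
| larch | 0.24 M | 4.8 mM | 120 °C |  | 4.0 d |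
| alder | 0.24 M | 4.8 mM | 60 °C |  | 4.0 d |
| oak | 0.24 M | 4.8 mM | 100 °C |  | 4.0 d |

- Monday's (time / d: Z / %, L / %): 0.625: 0, 2.3; 1.67: 1.0, 7.2; 3.00: 1.5, 12.5; 4.00: 1.2, 16.8; 6.00: 1.8, 23.6; 8.00: 3.2, 29.7
- Thursday's (time / h: Z / %, L / %): 2.50: 2.3, 1.9; 8.00: 3.1, 6.0; 12.0: 4.2, 8.8; 20.0: 6.6, 13.6; 25.0: 8.0, 16.8; 40.0: 10.3, 22.2
- Tuesday's (time / d: Z / %, L / %): 0.625: 0.3, 3.2; 1.25: 1.0, 5.4; 2.00: 0.3, 8.1; 4.00: 2.2, 16.7; 8.00: 2.8, 30.4

(readings scatter by 0.5 percentage points)

1. the flask with the highest share of Z in all that became Z or L or G ("all alike" if they lie within 1.5 percentage points) (elm / larch / alder / oak / all alike)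
2. share of Z in all that became Z or L or G, elm
3. share of Z in all that became Z or L or G, larch
4. share of Z in all that became Z or L or G, alder
5. share of Z in all that became Z or L or G, oak



I compared the two products through r = [Z]/[L]. At their last readings, Monday gave 0.108 and Tuesday 0.0921, though [E] and [D] differed, so I pooled them. On Thursday r went from 0.517 at 8.00 h to 0.464 at 40.0 h. That was little drift for this scatter, so I pooled the last two readings.

Monday and Tuesday, 55 °C: r = 0.0998

Thursday, 90 °C: r = 0.469

B = 5270 K

B is the slope of ln r against reciprocal temperature. Carried from Thursday, it gave me r = 1.42 for larch, so Z/(Z+L) = 58.7%. For alder it gave r = 0.127, so 11.3%. The tables held Z and L, not G, and any G lowers these shares. I committed to larch, with 58.7% as its upper figure.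

The forecast named larch, with 23% for elm, 55% for larch, 11.5% for alder and 39% for oak. My larch figure was higher than its figure. Its words were: “G was never measured. I assume it is minor, but it could matter when hot, and Z might degrade there, so the larch and oak estimates are shaded down”.

The flasks gave 22.7% for elm, 43.6% for larch, 11.0% for alder and 34.5% for oak, so larch stood higher than the others, 11 percentage points below the forecast. In larch the half-life of Z by the forward step to G alone was 0.40 d, shorter than the 4.0 d of the run. G ended at 5.53% beside Z at 9.63%. The r from B, 1.42, with that G/Z of 0.574, gives Z/(Z+L+G) = 43.9%.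

    E + D ⇌ Z + D, rate k1*[E]*[D] forward; the back reaction follows from the equilibrium constant (K = 0.290, k = 2.21 /M/h, Ea = 86.0 kJ/mol, ΔH = −52.0 kJ/mol)
    Z + D ⇌ L + D, rate k2*[D]*[Z] forward; the back reaction follows from the equilibrium constant (K = 1.50, k = 99.4 /M/h, Ea = 52.0 kJ/mol, ΔH = −45.0 kJ/mol)
    L ⇌ E (k = 0.0149 /h, Ea = 125 kJ/mol)
    Z ⇌ G (K = 0.520, k = 0.0105 /h, Ea = 118 kJ/mol, ΔH = 6.00 kJ/mol)
    (constants at 100 °C)

For a repeat of larch at 145 °C, B gives r = 3.16, and larch's G/Z then gives a share of 52.9%. The computed flask gave 51.1%, with Z at 4.37% and G at 2.80%.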